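**Target 14:** robinetinidol-(4α→8)-epigallocatechin; upper unit 2R,3S,4S (2,3-trans-3,4-trans, 5-deoxy ring A), lower unit 2R,3R.

Assumption: (−)-epigallocatechin (bulk green-tea isolate) is taken as a cheap commercial chiral-pool starting material, and the hand of the chiral acid in step 5 is chosen to give the 2S chromene, the two antipodes being compared in the first run.

**Retrosynthetic overview**
1. 14 ⇐ nona-O-benzyl ether 13 by one global hydrogenolysis; the lower unit (rings D, E, F) comes intact from (−)-epigallocatechin 4.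
2. 13 ⇐ 4-aryl-2H-chromene 11 by syn hydroboration–oxidation of C3=C4 (C3–O bond; C3 and C4 relayed from C2).
3. Key disconnection, O1–C2 of ring C: 11 ⇐ tertiary allylic alcohol 9 by a catalyst-controlled dehydrative C–O ring closure that sets C2. The interflavan C4–C8 bond is already present as a planar, stereochemically silent junction.
4. 9 ⇐ 8-metalated penta-O-benzyl-epigallocatechin (4 → 5 → 6 → 7) + chalcone 3 (from 1 + 2).
5. Ring order: D, E, F bought (chiral pool); A and B bought as arenes; ring C closed last.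

**Route**

Step 1
Reactants: 1 1-[4-(benzyloxy)-2-hydroxyphenyl]ethan-1-one; 2 3,4,5-tris(benzyloxy)benzaldehyde
Product: 3 (E)-1-[4-(benzyloxy)-2-hydroxyphenyl]-3-[3,4,5-tris(benzyloxy)phenyl]prop-2-en-1-one (chalcone)
Conditions: KOH (3 equiv), EtOH–THF, 20 °C, 36 h; AcOH work-up
Reagents that add atoms: none
Why: Claisen–Schmidt (crossed aldol) condensation, in which the methyl ketone enolate adds to the non-enolisable aldehyde and E1cB loss of water gives the conjugated E-enone; no stereocenter is formed.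

Step 2
Reactants: 4 (−)-epigallocatechin
Product: 5 (2R,3R)-5,7-bis(benzyloxy)-2-[3,4,5-tris(benzyloxy)phenyl]chroman-3-ol
Conditions: BnBr (5.5 equiv), K2CO3 (6 equiv), DMF, Ar, 0 → 20 °C, 16 h
Reagents that add atoms: benzyl bromide, BrCc1ccccc1
Why: Williamson ether synthesis, in which K2CO3 ionises only the five phenols so the secondary 3-OH stays free and the chiral-pool centres C2 and C3 are untouched.

Step 3
Reactants: 5 penta-O-benzyl-epigallocatechin
Product: 6 (2R,3R)-5,7-bis(benzyloxy)-8-bromo-2-[3,4,5-tris(benzyloxy)phenyl]chroman-3-ol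
Conditions: NBS (1.0 equiv), CH2Cl2, −40 → 20 °C
Reagents that add atoms: N-bromosuccinimide, O=C1CCC(=O)N1Br
Why: Electrophilic aromatic bromination, which in 5,7-di-O-benzyl flavan-3-ols goes selectively to C8 of the phloroglucinol ring (as with the tetra-O-benzyl ethers of catechin and epicatechin), the tribenzyloxyphenyl ring being much less nucleophilic.

Step 4
Reactants: 6 8-bromo-penta-O-benzyl-epigallocatechin; 3 chalcone
Product: 9 (E)-1-[4-(benzyloxy)-2-hydroxyphenyl]-1-{(2R,3R)-5,7-bis(benzyloxy)-3-hydroxy-2-[3,4,5-tris(benzyloxy)phenyl]chroman-8-yl}-3-[3,4,5-tris(benzyloxy)phenyl]prop-2-en-1-ol as both carbinol epimers, via 8-lithio sodium alkoxide 7 (not isolated), via chalcone sodium phenoxide 8 (not isolated)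
Conditions: 6, NaH (1.05 equiv), THF, 0 → 20 °C; t-BuLi ((CH3)3CLi, 2.0 equiv), −78 °C; add 8 (1.2 equiv; from 3, NaH, THF, 0 °C); −78 → −40 °C; cold H2O quench; crude 9 filtered through Et3N-washed silica and used at once
Reagents that add atoms: none
Why: Bromine–lithium exchange followed by 1,2-addition of the hard aryllithium to the chalcone carbonyl (both OH groups masked as sodium salts) makes the interflavan C–C bond; the new carbinol centre needs no control because step 5 ionises it.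

Step 5
Reactants: 9 tertiary allylic alcohol
Product: 13 (2R,3S,4S)-7-(benzyloxy)-4-{(2R,3R)-5,7-bis(benzyloxy)-3-hydroxy-2-[3,4,5-tris(benzyloxy)phenyl]chroman-8-yl}-2-[3,4,5-tris(benzyloxy)phenyl]chroman-3-ol, via vinyl ortho-quinone methide 10 (not isolated), via (2S)-2H-chromene 11 (not isolated), via C3 alkylborane 12 (not isolated)
Conditions: chiral acid N-[4-oxido-2,6-bis(2,4,6-triisopropylphenyl)dinaphtho[2,1-d:1',2'-f][1,3,2]dioxaphosphepin-4-yl]-1,1,1-trifluoromethanesulfonamide (5 mol %, whichever enantiomer leads to the 2S chromene), 4 Å molecular sieves, toluene, −78 °C, dark; then Et3N (10 mol %), BH3·SMe2 (6 equiv), −78 → 20 °C; then NaOH, H2O2, THF, 0 °C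
Reagents that add atoms: borane–dimethyl sulfide, [BH3-][S+](C)C (hydrogen at C4; boron only in 12); hydrogen peroxide, OO (oxygen of the new 3-OH)
Why: Proposed new method: the chiral acid ionises the doubly benzylic, allylic C–OH of 9 at −78 °C to a 1,1,3-triarylallyl cation (10 in its O-protonated form) that stays a contact ion pair with the phosphoramide anion hydrogen-bonded to the phenol, and the phenol oxygen then closes on the styryl terminus (oxa-6π-type ring closure, new O1–C2 bond, ring C) from the face the anion leaves open, so that C2 (S, ring B α) is fixed by the catalyst and not by the remote lower unit, after which the acid- and light-labile chromene 11 is trapped in the same flask by the known hydroboration–oxidation of flav-3-enes, borane adding H and B syn across C3=C4 anti to ring B to give 3-OH β and the 4-aryl group α (2,3-trans-3,4-trans); the closest known reaction type is the chiral N-triflylphosphoramide-catalysed intramolecular allylic etherification of simple achiral 2-(1-hydroxyallyl)phenols to 2H-chromenes, which has not been shown on a 1,1-diaryl carbinol carrying a resident chiral, 2,6-dioxygenated flavan ring or under catalyst-versus-substrate control.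

Step 6
Reactants: 13 nona-O-benzyl dimer
Product: 14 robinetinidol-(4α→8)-epigallocatechin, (2R,3S,4S)-4-[(2R,3R)-3,5,7-trihydroxy-2-(3,4,5-trihydroxyphenyl)chroman-8-yl]-2-(3,4,5-trihydroxyphenyl)chromane-3,7-diol
Conditions: H2 (1 atm), Pd(OH)2/C, THF–MeOH–H2O, 20 °C; filter under Ar, Sephadex LH-20, lyophilise
Reagents that add atoms: none
Why: Catalytic hydrogenolysis of the nine aryl benzyl ethers, standard for benzylated proanthocyanidins, leaves the aliphatic C–O bonds, the interflavan C–C bond and all five stereocenters untouched.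

**Compound list**

1 | 1-[4-(benzyloxy)-2-hydroxyphenyl]ethan-1-one | CC(=O)c1ccc(OCc2ccccc2)cc1O | starting material
2 | 3,4,5-tris(benzyloxy)benzaldehyde | O=Cc1cc(OCc2ccccc2)c(OCc2ccccc2)c(OCc2ccccc2)c1 | starting material
3 | (E)-1-[4-(benzyloxy)-2-hydroxyphenyl]-3-[3,4,5-tris(benzyloxy)phenyl]prop-2-en-1-one | O=C(/C=C/c1cc(OCc2ccccc2)c(OCc2ccccc2)c(OCc2ccccc2)c1)c1ccc(OCc2ccccc2)cc1O | intermediate
4 | (−)-epigallocatechin, (2R,3R)-2-(3,4,5-trihydroxyphenyl)chromane-3,5,7-triol | O[C@@H]1Cc2c(O)cc(O)cc2O[C@@H]1c1cc(O)c(O)c(O)c1 | starting material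
5 | (2R,3R)-5,7-bis(benzyloxy)-2-[3,4,5-tris(benzyloxy)phenyl]chroman-3-ol | O[C@@H]1Cc2c(OCc3ccccc3)cc(OCc3ccccc3)cc2O[C@@H]1c1cc(OCc2ccccc2)c(OCc2ccccc2)c(OCc2ccccc2)c1 | intermediate
6 | (2R,3R)-5,7-bis(benzyloxy)-8-bromo-2-[3,4,5-tris(benzyloxy)phenyl]chroman-3-ol | O[C@@H]1Cc2c(OCc3ccccc3)cc(OCc3ccccc3)c(Br)c2O[C@@H]1c1cc(OCc2ccccc2)c(OCc2ccccc2)c(OCc2ccccc2)c1 | intermediate
7 | sodium (2R,3R)-5,7-bis(benzyloxy)-8-lithio-2-[3,4,5-tris(benzyloxy)phenyl]chroman-3-olate | [Na]O[C@@H]1Cc2c(OCc3ccccc3)cc(OCc3ccccc3)c([Li])c2O[C@@H]1c1cc(OCc2ccccc2)c(OCc2ccccc2)c(OCc2ccccc2)c1 | intermediate (not isolated)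
8 | sodium phenoxide of chalcone 3 | [Na]Oc1cc(OCc2ccccc2)ccc1C(=O)/C=C/c1cc(OCc2ccccc2)c(OCc2ccccc2)c(OCc2ccccc2)c1 | intermediate (not isolated)
9 | (E)-1-[4-(benzyloxy)-2-hydroxyphenyl]-1-{(2R,3R)-5,7-bis(benzyloxy)-3-hydroxy-2-[3,4,5-tris(benzyloxy)phenyl]chroman-8-yl}-3-[3,4,5-tris(benzyloxy)phenyl]prop-2-en-1-ol, carbinol centre unassigned (both epimers) | O[C@@H]1Cc2c(OCc3ccccc3)cc(OCc3ccccc3)c(C(O)(/C=C/c3cc(OCc4ccccc4)c(OCc4ccccc4)c(OCc4ccccc4)c3)c3ccc(OCc4ccccc4)cc3O)c2O[C@@H]1c1cc(OCc2ccccc2)c(OCc2ccccc2)c(OCc2ccccc2)c1 | intermediate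
10 | vinyl ortho-quinone methide, 3-(benzyloxy)-6-[1-(lower-unit-8-yl)-3-(3,4,5-tribenzyloxyphenyl)allylidene]cyclohexa-2,4-dien-1-one (drawn neutral; O-protonated and ion-paired with the acid in the flask) | O[C@@H]1Cc2c(OCc3ccccc3)cc(OCc3ccccc3)c(C(/C=C/c3cc(OCc4ccccc4)c(OCc4ccccc4)c(OCc4ccccc4)c3)=C3C=CC(OCc4ccccc4)=CC3=O)c2O[C@@H]1c1cc(OCc2ccccc2)c(OCc2ccccc2)c(OCc2ccccc2)c1 | intermediate (not isolated)
11 | (2S)-7-(benzyloxy)-4-{(2R,3R)-5,7-bis(benzyloxy)-3-hydroxy-2-[3,4,5-tris(benzyloxy)phenyl]chroman-8-yl}-2-[3,4,5-tris(benzyloxy)phenyl]-2H-chromene (ring B α) | c3ccccc3COc1ccc2c(c1)O[C@H](c1cc(OCc3ccccc3)c(OCc3ccccc3)c(OCc3ccccc3)c1)C=C2c1c(OCc3ccccc3)cc(OCc3ccccc3)c2c1O[C@H](c1cc(OCc3ccccc3)c(OCc3ccccc3)c(OCc3ccccc3)c1)[C@H](O)C2 | intermediate (not isolated)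
12 | C3 alkylborane, same relative configuration as 13 with BH2 in place of the upper 3-OH and the lower 3-oxygen as O–BH2 | c3ccccc3COc1ccc2c(c1)O[C@H](c1cc(OCc3ccccc3)c(OCc3ccccc3)c(OCc3ccccc3)c1)[C@@H](B)[C@@H]2c1c(OCc3ccccc3)cc(OCc3ccccc3)c2c1O[C@H](c1cc(OCc3ccccc3)c(OCc3ccccc3)c(OCc3ccccc3)c1)[C@H](OB)C2 | intermediate (not isolated)
13 | (2R,3S,4S)-7-(benzyloxy)-4-{(2R,3R)-5,7-bis(benzyloxy)-3-hydroxy-2-[3,4,5-tris(benzyloxy)phenyl]chroman-8-yl}-2-[3,4,5-tris(benzyloxy)phenyl]chroman-3-ol | c3ccccc3COc1ccc2c(c1)O[C@H](c1cc(OCc3ccccc3)c(OCc3ccccc3)c(OCc3ccccc3)c1)[C@@H](O)[C@@H]2c1c(OCc3ccccc3)cc(OCc3ccccc3)c2c1O[C@H](c1cc(OCc3ccccc3)c(OCc3ccccc3)c(OCc3ccccc3)c1)[C@H](O)C2 | intermediate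
14 | robinetinidol-(4α→8)-epigallocatechin | Oc1ccc2c(c1)O[C@H](c1cc(O)c(O)c(O)c1)[C@@H](O)[C@@H]2c1c(O)cc(O)c2c1O[C@H](c1cc(O)c(O)c(O)c1)[C@H](O)C2 | target

**Count and risks**

Total steps: 6. Longest linear sequence: 5 steps (4 → 5 → 6 → 9 → 13 → 14); step 1 feeds in convergently.

Steps most likely to fail:

Step 5 (the proposed new ring closure). The resident lower unit or a long-lived cation may erode catalyst control, and uncatalysed closure may compete. The fallback uses known chemistry and sets out from 9. An achiral acid, diphenyl phosphate (PhO)2P(O)OH (5 mol %, CH2Cl2, −40 °C), effects the ordinary acid-catalysed dehydrative cyclisation of a 2-(1-hydroxyallyl)phenol to the 2H-chromene. This gives 11 together with its C2 epimer, the (2R)-chromene F1. Because the lower unit is homochiral the two are diastereomers and are separated by preparative HPLC on silica. F1 is returned to the same acid at 20 °C, where reversible C2–O ionisation re-equilibrates it to the 11/F1 mixture, and is separated again. The pooled 11 is hydroborated and oxidised as in the second stage of step 5, and the fallback comes back to the route at 13.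

Step 4 (aryllithium addition to the chalcone). The hindered 2,6-dioxygenated aryllithium may add slowly to the phenoxide-deactivated enone or add 1,4, and 9 may ionise on work-up. The fallback sets out from 3 and 6.
- Chalcone 3 is isomerised (NaOAc, EtOH, reflux; intramolecular oxa-Michael addition) to the racemic flavanone F2, which has neither a free phenol nor a conjugate position.
- Species 7, made from 6 as before, is transmetalated with CeCl3 to the organocerium reagent F3.
- F3 adds to the C4 carbonyl of F2 without enolising it and gives the tertiary 4-aryl-flavan-4-ol F4.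
- Pyridinium p-toluenesulfonate in CH2Cl2 at 0 °C dehydrates F4 to the chromene pair 11/F1, which is separated and recycled as described above.
- Hydroboration–oxidation of 11 as in step 5 brings the route back at 13.

Step 6 (global hydrogenolysis). Cleavage of nine ethers may stall, benzylic C2–O1 bonds may open on the metal, and the free pyrogallol units oxidise in air. The fallback sets out from 13: Lewis-acid debenzylation with BCl3 and pentamethylbenzene as benzyl-cation scavenger (CH2Cl2, −78 °C, MeOH quench), with no metal surface and no hydrogen. The interflavan bond of a 5-deoxy upper unit is comparatively acid-stable. It comes back at 14 directly and no new compound is made (F0).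

Further compounds
F1 | step 5 | (2R)-7-(benzyloxy)-4-{(2R,3R)-5,7-bis(benzyloxy)-3-hydroxy-2-[3,4,5-tris(benzyloxy)phenyl]chroman-8-yl}-2-[3,4,5-tris(benzyloxy)phenyl]-2H-chromene (C2 epimer of 11) | c3ccccc3COc1ccc2c(c1)O[C@@H](c1cc(OCc3ccccc3)c(OCc3ccccc3)c(OCc3ccccc3)c1)C=C2c1c(OCc3ccccc3)cc(OCc3ccccc3)c2c1O[C@H](c1cc(OCc3ccccc3)c(OCc3ccccc3)c(OCc3ccccc3)c1)[C@H](O)C2
F2 | step 4 | rac-7-(benzyloxy)-2-[3,4,5-tris(benzyloxy)phenyl]chroman-4-one | O=C1CC(c2cc(OCc3ccccc3)c(OCc3ccccc3)c(OCc3ccccc3)c2)Oc2cc(OCc3ccccc3)ccc12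
F3 | step 4 | sodium (2R,3R)-5,7-bis(benzyloxy)-8-(dichlorocerio)-2-[3,4,5-tris(benzyloxy)phenyl]chroman-3-olate | [Na]O[C@@H]1Cc2c(OCc3ccccc3)cc(OCc3ccccc3)c([Ce](Cl)Cl)c2O[C@@H]1c1cc(OCc2ccccc2)c(OCc2ccccc2)c(OCc2ccccc2)c1
F4 | step 4 | 7-(benzyloxy)-4-{(2R,3R)-5,7-bis(benzyloxy)-3-hydroxy-2-[3,4,5-tris(benzyloxy)phenyl]chroman-8-yl}-2-[3,4,5-tris(benzyloxy)phenyl]chroman-4-ol, upper C2 and C4 unassigned (mixture) | c3ccccc3COc1ccc2c(c1)OC(c1cc(OCc3ccccc3)c(OCc3ccccc3)c(OCc3ccccc3)c1)CC2(O)c1c(OCc3ccccc3)cc(OCc3ccccc3)c2c1O[C@H](c1cc(OCc3ccccc3)c(OCc3ccccc3)c(OCc3ccccc3)c1)[C@H](O)C2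
F0 | step 6 | none | none
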